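**Retrosynthetic overview**
1. Target 25 ⇐ acetylation of the 4-exo alcohol 24 ⇐ C4 reduction, then retro-aldol/aldol epimerisation, of bicyclic enedione 19.
2. 19 ⇐ intramolecular aldol condensation (C2=C3) of keto-aldehyde 16; the six-membered ring (C1–C2–C3–C4–C5–C8) is formed last.
3. 16 ⇐ cyclopentanone 12: C5–C4 bond by aldol with methoxyacetaldehyde, C1–allyl by β-keto ester alkylation.
4. 12 ⇐ Dieckmann cyclisation of adipate 10; the five-membered ring (C8–C1–C7–C6–C5) is formed first.
5. 10 ⇐ Michael adduct 5 (C6–C7 bond, both stereocentres) ⇐ arylidene malonate 3 (from veratraldehyde and dimethyl malonate) + propanal.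

Assumption (one line): the C1–C8 locants of the target bicyclo[3.2.1]octene are used for the corresponding atoms of every intermediate, and a stereocentre left unspecified in a SMILES string is an inconsequential epimer mixture.

**Step 1**
Reactants: 1 3,4-dimethoxybenzaldehyde; 2 dimethyl malonate
Product: 3 dimethyl 2-(3,4-dimethoxybenzylidene)propanedioate
Conditions: piperidine (10 mol %), AcOH (10 mol %), toluene, reflux, Dean–Stark
Reagents that add atoms: none
Why: Knoevenagel (aldol-type) condensation of a non-enolisable aryl aldehyde with an active methylene compound, driven by azeotropic removal of water.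

**Step 2**
Reactants: 3 dimethyl 2-(3,4-dimethoxybenzylidene)propanedioate; 4 propanal
Product: 5 dimethyl 2-[(1R,2R)-1-(3,4-dimethoxyphenyl)-2-methyl-3-oxopropyl]propanedioate
Conditions: 4 (5 equiv), (S)-2-[diphenyl(trimethylsilyloxy)methyl]pyrrolidine (20 mol %), 4-nitrophenol (20 mol %), CHCl3, 4 °C to rt
Reagents that add atoms: none
Why: Enamine-catalysed asymmetric intermolecular Michael addition to an alkylidene malonate; by analogy with the nitroalkene series the (S)-diarylprolinol silyl ether shields one enamine face and the synclinal transition state gives the syn adduct, setting C7 (R) and C6 (R) in one step.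

**Step 3**
Reactants: 5 dimethyl 2-[(1R,2R)-1-(3,4-dimethoxyphenyl)-2-methyl-3-oxopropyl]propanedioate
Product: 6 dimethyl 2-[(1R,2R)-1-(3,4-dimethoxyphenyl)-4-methoxy-2-methylbut-3-en-1-yl]propanedioate (E/Z mixture)
Conditions: Ph3P(CH2OMe)Cl (2.5 equiv), KN(SiMe3)2 (2.4 equiv), THF, −78 °C to 0 °C; then 5 at −78 °C, warm to 0 °C
Reagents that add atoms: (methoxymethyl)triphenylphosphonium chloride, COC[P+](c1ccccc1)(c1ccccc1)c1ccccc1.[Cl-]
Why: Wittig methoxymethylenation for one-carbon homologation; excess ylide absorbs the acidic malonate proton and the low temperature keeps the α-methyl aldehyde stereocentre (C7) intact.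

**Step 4**
Reactants: 6 dimethyl 2-[(1R,2R)-1-(3,4-dimethoxyphenyl)-4-methoxy-2-methylbut-3-en-1-yl]propanedioate
Product: 7 dimethyl 2-[(1S,2S)-1-(3,4-dimethoxyphenyl)-4-methoxy-2-methylbut-3-en-1-yl]-2-hydroxypropanedioate (E/Z mixture)
Conditions: NaH (1.1 equiv), THF, 0 °C; then 2-(phenylsulfonyl)-3-phenyloxaziridine (1.3 equiv), −78 °C to 0 °C; AcOH
Reagents that add atoms: 2-(phenylsulfonyl)-3-phenyloxaziridine, O=S(=O)(c1ccccc1)N1OC1c1ccccc1
Why: Davis enolate hydroxylation of the only acidic C–H (the malonate methine, future C5); the sulfonyloxaziridine does not touch the enol ether at low temperature and no stereocentre is created (the descriptors change only through CIP priorities).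

**Step 5**
Reactants: 7 dimethyl 2-[(1S,2S)-1-(3,4-dimethoxyphenyl)-4-methoxy-2-methylbut-3-en-1-yl]-2-hydroxypropanedioate
Product: 8 dimethyl 2-[(1S,2S)-1-(3,4-dimethoxyphenyl)-4-methoxy-2-methylbut-3-en-1-yl]-2-methoxypropanedioate (E/Z mixture)
Conditions: NaH (1.2 equiv), MeI (3 equiv), DMF, 0 °C to rt
Reagents that add atoms: iodomethane, CI
Why: Williamson O-methylation of the tertiary alkoxide, which is the only acidic site left and cannot lactonise because the remote ester is still masked as the enol ether.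

**Step 6**
Reactants: 8 dimethyl 2-[(1S,2S)-1-(3,4-dimethoxyphenyl)-4-methoxy-2-methylbut-3-en-1-yl]-2-methoxypropanedioate
Product: 9 trimethyl (2S,3S)-2-(3,4-dimethoxyphenyl)-1-methoxy-3-methylbutane-1,1,4-tricarboxylate
Conditions: [C5H5NH][CrO3Cl] (pyridinium chlorochromate, 2.5 equiv), 4 Å sieves, CH2Cl2, rt
Reagents that add atoms: pyridinium chlorochromate, c1cc[nH+]cc1.[O-][Cr](=O)(=O)Cl
Why: Chlorochromate oxidation of a methyl enol ether to the methyl ester (oxygen transfer then 1,2-hydride shift) completes the homologation to the C1H2–C2O2Me unit without affecting C6 or C7.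

**Step 7**
Reactants: 9 trimethyl (2S,3S)-2-(3,4-dimethoxyphenyl)-1-methoxy-3-methylbutane-1,1,4-tricarboxylate
Product: 10 dimethyl (3S,4S)-3-(3,4-dimethoxyphenyl)-2-methoxy-4-methylhexanedioate (C2 epimers)
Conditions: LiCl (3 equiv), H2O (2 equiv), DMSO, 150 °C
Reagents that add atoms: none
Why: Krapcho dealkoxycarbonylation removes one ester of the geminal diester only (the isolated ester is inert), leaving the α-methoxy ester whose C5 configuration is irrelevant because C5 is enolised later.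

**Step 8**
Reactants: 10 dimethyl (3S,4S)-3-(3,4-dimethoxyphenyl)-2-methoxy-4-methylhexanedioate
Product: 11 methyl (2R,3S)-3-(3,4-dimethoxyphenyl)-4-methoxy-2-methyl-5-oxocyclopentane-1-carboxylate (C1/C4 epimers, keto–enol mixture)
Conditions: NaOMe (1.5 equiv), MeOH, reflux; then AcOH, 0 °C
Reagents that add atoms: none
Why: Dieckmann condensation under equilibrating conditions gives only the regioisomer that can form a stabilised β-keto ester enolate (C1 attacks the C8 ester; the alternative product has a quaternary, non-enolisable α-carbon and reverts), closing the trans-disubstituted cyclopentanone.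

**Step 9**
Reactants: 11 methyl (2R,3S)-3-(3,4-dimethoxyphenyl)-4-methoxy-2-methyl-5-oxocyclopentane-1-carboxylate
Product: 12 methyl (1R,2R,3S)-1-allyl-3-(3,4-dimethoxyphenyl)-4-methoxy-2-methyl-5-oxocyclopentane-1-carboxylate (C4 epimers)
Conditions: K2CO3 (2 equiv), allyl bromide (1.5 equiv), acetone, 50 °C
Reagents that add atoms: allyl bromide, C=CCBr
Why: C-alkylation of the β-keto ester enolate; the electrophile approaches anti to the adjacent C7 methyl group, so the allyl group ends trans to methyl and the ester (future C2) cis to it, fixing the quaternary C1 (minor epimer removed by chromatography).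

**Step 10**
Reactants: 12 methyl (1R,2R,3S)-1-allyl-3-(3,4-dimethoxyphenyl)-4-methoxy-2-methyl-5-oxocyclopentane-1-carboxylate; 13 methoxyacetaldehyde
Product: 14 methyl (1R,2R,3S,4S)-1-allyl-3-(3,4-dimethoxyphenyl)-4-(1-hydroxy-2-methoxyethyl)-4-methoxy-2-methyl-5-oxocyclopentane-1-carboxylate (carbinol epimers)
Conditions: LiN(iPr)2 (1.2 equiv), THF, −78 °C; then 13 (2 equiv), −78 °C, 20 min; AcOH at −78 °C
Reagents that add atoms: none
Why: Intermolecular lithium-enolate aldol addition; C1 is quaternary so only C5 can enolise, and the aldehyde adds to the enolate face anti to the adjacent C6 aryl group, placing the new C4 arm cis to the C1 ester and the methoxy group cis to aryl (C5 S).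

**Step 11**
Reactants: 14 methyl (1R,2R,3S,4S)-1-allyl-3-(3,4-dimethoxyphenyl)-4-(1-hydroxy-2-methoxyethyl)-4-methoxy-2-methyl-5-oxocyclopentane-1-carboxylate
Product: 15 (2S,3R,4S,5R)-2-allyl-4-(3,4-dimethoxyphenyl)-2-(hydroxymethyl)-5-(1-hydroxy-2-methoxyethyl)-5-methoxy-3-methylcyclopentan-1-ol (both secondary carbinols as mixtures)
Conditions: LiAlH4 (4 equiv), THF, 0 °C to rt; H2O/aq NaOH work-up
Reagents that add atoms: none
Why: Exhaustive hydride reduction of ketone and ester avoids any chemoselectivity problem, since all three oxygens are brought back to the carbonyl level together in the next step.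

**Step 12**
Reactants: 15 (2S,3R,4S,5R)-2-allyl-4-(3,4-dimethoxyphenyl)-2-(hydroxymethyl)-5-(1-hydroxy-2-methoxyethyl)-5-methoxy-3-methylcyclopentan-1-ol
Product: 16 (1S,2R,3S,4R)-1-allyl-3-(3,4-dimethoxyphenyl)-4-methoxy-4-(methoxyacetyl)-2-methyl-5-oxocyclopentane-1-carbaldehyde
Conditions: (COCl)2 (5 equiv), DMSO (10 equiv), CH2Cl2, −78 °C; then Et3N (15 equiv), −78 °C to 0 °C; used crude
Reagents that add atoms: none
Why: Swern oxidation activates all three hydroxyls before base is added, so the triol goes directly to the keto-aldehyde-ketone without lactol formation and over-oxidation; the quaternary C1 and C5 cannot epimerise.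

**Step 13**
Reactants: 16 (1S,2R,3S,4R)-1-allyl-3-(3,4-dimethoxyphenyl)-4-methoxy-4-(methoxyacetyl)-2-methyl-5-oxocyclopentane-1-carbaldehyde
Product: 19 (1S,5R,6S,7R)-1-allyl-6-(3,4-dimethoxyphenyl)-3,5-dimethoxy-7-methylbicyclo[3.2.1]oct-2-ene-4,8-dione, via aldol 17 (not isolated), via mesylate 18 (not isolated)
Conditions: DBU (0.3 equiv), CH2Cl2, 0 °C to rt; then MsCl (1.5 equiv), Et3N (4 equiv), 0 °C to rt
Reagents that add atoms: none
Why: Intramolecular aldol condensation between the only enolisable position (the methoxyacetyl CH2, C3) and the non-enolisable C2 aldehyde on the cis-disposed arms closes the six-membered ring, and mesylation/E1cB elimination gives the ring-constrained cis C2=C3 enol-ether enone under non-nucleophilic conditions that avoid retro-Claisen cleavage.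

**Step 14**
Reactants: 19 (1S,5R,6S,7R)-1-allyl-6-(3,4-dimethoxyphenyl)-3,5-dimethoxy-7-methylbicyclo[3.2.1]oct-2-ene-4,8-dione
Product: 20 (1S,4R,5S,6S,7R)-1-allyl-6-(3,4-dimethoxyphenyl)-4-hydroxy-3,5-dimethoxy-7-methylbicyclo[3.2.1]oct-2-en-8-one (4-endo alcohol)
Conditions: NaBH4 (1.0 equiv), CeCl3·7H2O (1.2 equiv), MeOH/THF (1:1), −78 °C, 30 min; AcOH quench
Reagents that add atoms: none
Why: Luche 1,2-reduction is expected to take the conjugated C4 carbonyl in preference to the C8 ketone flanked by two quaternary bridgeheads; hydride should enter from the more open exo face (C8 side, away from the endo hydrogen on C6), giving the 4R (endo) alcohol, which step 15 corrects.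

**Step 15**
Reactants: 20 (1S,4R,5S,6S,7R)-1-allyl-6-(3,4-dimethoxyphenyl)-4-hydroxy-3,5-dimethoxy-7-methylbicyclo[3.2.1]oct-2-en-8-one
Product: 24 (1S,4S,5S,6S,7R)-1-allyl-6-(3,4-dimethoxyphenyl)-4-hydroxy-3,5-dimethoxy-7-methylbicyclo[3.2.1]oct-2-en-8-one (4-exo alcohol), via endo lithium alkoxide 21 (not isolated), via ring-opened lithium enolate 22 (not isolated), via exo lithium alkoxide 23 (not isolated)
Conditions: LiN(SiMe3)2 (1.1 equiv), THF, −78 °C, then 0 °C, 1 h; recool to −78 °C; AcOH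
Reagents that add atoms: none
Why: Retro-aldol/aldol equilibration of the β-alkoxy ketone, in which the C4–C5 bond opens to the cis-enal enolate and recloses through a lithium-chelated closed transition state, is expected to favour the aldolate whose O4 is syn to the C8 carbonyl (exo, 4S), the only epimer that can chelate lithium between O4 and O8, and cold protonation freezes it (C5 is re-formed with the same configuration because the tether allows only cis bridging).

**Step 16**
Reactants: 24 (1S,4S,5S,6S,7R)-1-allyl-6-(3,4-dimethoxyphenyl)-4-hydroxy-3,5-dimethoxy-7-methylbicyclo[3.2.1]oct-2-en-8-one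
Product: 25 (1S,4S,5S,6S,7R)-1-allyl-6-(3,4-dimethoxyphenyl)-3,5-dimethoxy-7-methyl-8-oxobicyclo[3.2.1]oct-2-en-4-yl acetate
Conditions: Ac2O (3 equiv), pyridine, DMAP (10 mol %), CH2Cl2, 0 °C to rt
Reagents that add atoms: acetic anhydride, CC(=O)OC(C)=O
Why: DMAP-catalysed O-acylation of the secondary alcohol with retention at C4; the weakly basic, acid-free conditions do not trigger retro-aldol or cleavage of the benzylic C5–C6 bond.

**Compound list**
1 | 3,4-dimethoxybenzaldehyde (veratraldehyde) | COc1ccc(C=O)cc1OC | starting material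
2 | dimethyl malonate | COC(=O)CC(=O)OC | starting material
3 | dimethyl 2-(3,4-dimethoxybenzylidene)propanedioate | COC(=O)C(=Cc1ccc(OC)c(OC)c1)C(=O)OC | intermediate
4 | propanal | CCC=O | starting material
5 | dimethyl 2-[(1R,2R)-1-(3,4-dimethoxyphenyl)-2-methyl-3-oxopropyl]propanedioate | O=C[C@H](C)[C@@H](c1ccc(OC)c(OC)c1)C(C(=O)OC)C(=O)OC | intermediate
6 | dimethyl 2-[(1R,2R)-1-(3,4-dimethoxyphenyl)-4-methoxy-2-methylbut-3-en-1-yl]propanedioate (E/Z mixture) | COC=C[C@H](C)[C@@H](c1ccc(OC)c(OC)c1)C(C(=O)OC)C(=O)OC | intermediate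
7 | dimethyl 2-[(1S,2S)-1-(3,4-dimethoxyphenyl)-4-methoxy-2-methylbut-3-en-1-yl]-2-hydroxypropanedioate (E/Z mixture) | COC=C[C@H](C)[C@@H](c1ccc(OC)c(OC)c1)C(O)(C(=O)OC)C(=O)OC | intermediate
8 | dimethyl 2-[(1S,2S)-1-(3,4-dimethoxyphenyl)-4-methoxy-2-methylbut-3-en-1-yl]-2-methoxypropanedioate (E/Z mixture) | COC=C[C@H](C)[C@@H](c1ccc(OC)c(OC)c1)C(OC)(C(=O)OC)C(=O)OC | intermediate
9 | trimethyl (2S,3S)-2-(3,4-dimethoxyphenyl)-1-methoxy-3-methylbutane-1,1,4-tricarboxylate | COC(=O)C[C@H](C)[C@@H](c1ccc(OC)c(OC)c1)C(OC)(C(=O)OC)C(=O)OC | intermediate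
10 | dimethyl (3S,4S)-3-(3,4-dimethoxyphenyl)-2-methoxy-4-methylhexanedioate (C2 epimers) | COC(=O)C[C@H](C)[C@@H](c1ccc(OC)c(OC)c1)C(OC)C(=O)OC | intermediate
11 | methyl (2R,3S)-3-(3,4-dimethoxyphenyl)-4-methoxy-2-methyl-5-oxocyclopentane-1-carboxylate (C1/C4 epimers) | COC(=O)C1C(=O)C(OC)[C@H](c2ccc(OC)c(OC)c2)[C@H]1C | intermediate
12 | methyl (1R,2R,3S)-1-allyl-3-(3,4-dimethoxyphenyl)-4-methoxy-2-methyl-5-oxocyclopentane-1-carboxylate (C4 epimers) | C=CC[C@]1(C(=O)OC)C(=O)C(OC)[C@H](c2ccc(OC)c(OC)c2)[C@H]1C | intermediate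
13 | methoxyacetaldehyde | COCC=O | starting material
14 | methyl (1R,2R,3S,4S)-1-allyl-3-(3,4-dimethoxyphenyl)-4-(1-hydroxy-2-methoxyethyl)-4-methoxy-2-methyl-5-oxocyclopentane-1-carboxylate (carbinol epimers) | C=CC[C@]1(C(=O)OC)C(=O)[C@@](OC)(C(O)COC)[C@H](c2ccc(OC)c(OC)c2)[C@H]1C | intermediate
15 | (2S,3R,4S,5R)-2-allyl-4-(3,4-dimethoxyphenyl)-2-(hydroxymethyl)-5-(1-hydroxy-2-methoxyethyl)-5-methoxy-3-methylcyclopentan-1-ol (secondary carbinols as mixtures) | C=CC[C@]1(CO)C(O)[C@@](OC)(C(O)COC)[C@H](c2ccc(OC)c(OC)c2)[C@H]1C | intermediate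
16 | (1S,2R,3S,4R)-1-allyl-3-(3,4-dimethoxyphenyl)-4-methoxy-4-(methoxyacetyl)-2-methyl-5-oxocyclopentane-1-carbaldehyde | C=CC[C@]1(C=O)C(=O)[C@@](OC)(C(=O)COC)[C@H](c2ccc(OC)c(OC)c2)[C@H]1C | intermediate
17 | (1S,5R,6S,7R)-1-allyl-6-(3,4-dimethoxyphenyl)-2-hydroxy-3,5-dimethoxy-7-methylbicyclo[3.2.1]octane-4,8-dione (C2/C3 epimers) | C=CC[C@]12C(O)C(OC)C(=O)[C@](OC)(C1=O)[C@H](c3ccc(OC)c(OC)c3)[C@H]2C | intermediate
18 | 2-O-methanesulfonate of 17 (C2/C3 epimers) | C=CC[C@]12C(OS(C)(=O)=O)C(OC)C(=O)[C@](OC)(C1=O)[C@H](c3ccc(OC)c(OC)c3)[C@H]2C | intermediate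
19 | (1S,5R,6S,7R)-1-allyl-6-(3,4-dimethoxyphenyl)-3,5-dimethoxy-7-methylbicyclo[3.2.1]oct-2-ene-4,8-dione | C=CC[C@]12C=C(OC)C(=O)[C@](OC)(C1=O)[C@H](c3ccc(OC)c(OC)c3)[C@H]2C | intermediate
20 | (1S,4R,5S,6S,7R)-1-allyl-6-(3,4-dimethoxyphenyl)-4-hydroxy-3,5-dimethoxy-7-methylbicyclo[3.2.1]oct-2-en-8-one (4-endo alcohol) | C=CC[C@]12C=C(OC)[C@@H](O)[C@](OC)(C1=O)[C@H](c3ccc(OC)c(OC)c3)[C@H]2C | intermediate
21 | lithium alkoxide of 20 (4R) | C=CC[C@]12C=C(OC)[C@@H](O[Li])[C@](OC)(C1=O)[C@H](c3ccc(OC)c(OC)c3)[C@H]2C | intermediate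
22 | lithium (3S,4R,5S)-5-allyl-3-(3,4-dimethoxyphenyl)-2-methoxy-5-[(1E)-2-methoxy-3-oxoprop-1-en-1-yl]-4-methylcyclopent-1-en-1-olate (ring carbon cis to CHO) | C=CC[C@]1(/C=C(\C=O)OC)C(O[Li])=C(OC)[C@H](c2ccc(OC)c(OC)c2)[C@H]1C | intermediate
23 | lithium alkoxide of 24 (4S) | C=CC[C@]12C=C(OC)[C@H](O[Li])[C@](OC)(C1=O)[C@H](c3ccc(OC)c(OC)c3)[C@H]2C | intermediate
24 | (1S,4S,5S,6S,7R)-1-allyl-6-(3,4-dimethoxyphenyl)-4-hydroxy-3,5-dimethoxy-7-methylbicyclo[3.2.1]oct-2-en-8-one (4-exo alcohol) | C=CC[C@]12C=C(OC)[C@H](O)[C@](OC)(C1=O)[C@H](c3ccc(OC)c(OC)c3)[C@H]2C | intermediate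
25 | (1S,4S,5S,6S,7R)-1-allyl-6-(3,4-dimethoxyphenyl)-3,5-dimethoxy-7-methyl-8-oxobicyclo[3.2.1]oct-2-en-4-yl acetate | C=CC[C@]12C=C(OC)[C@H](OC(C)=O)[C@](OC)(C1=O)[C@H](c3ccc(OC)c(OC)c3)[C@H]2C | target

**Total step count:** 16. **Longest linear sequence:** 16 steps (1 → 25; the route is fully linear).

**Three steps most likely to fail, with fallbacks**

Step 15 (C4 epimerisation) is the least certain step. It rests on the chelated exo aldolate being both reachable and favoured over the ring-opened enal, and I have no direct precedent for this system. The fallback sets out from 20 and inverts C4 by substitution instead of equilibration. Mitsunobu reaction with chloroacetic acid (PPh3, DIAD, toluene, 0 °C to rt) gives (1S,4S,5S,6S,7R)-1-allyl-6-(3,4-dimethoxyphenyl)-3,5-dimethoxy-7-methyl-8-oxobicyclo[3.2.1]oct-2-en-4-yl chloroacetate F6. Neutral removal of the chloroacetyl group with thiourea and NaHCO3 in EtOH at 50 °C then returns the route at 24. This displacement is at a hindered centre next to a quaternary carbon, so it is itself uncertain.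

Step 14 (Luche reduction) may also reduce the strained C8 ketone. The fallback sets out from 19 and accepts over-reduction. Excess NaBH4 in MeOH at 0 °C gives 1-allyl-6-(3,4-dimethoxyphenyl)-3,5-dimethoxy-7-methylbicyclo[3.2.1]oct-2-ene-4,8-diol with the ring stereocentres of 20 (4-endo OH, C8 carbinol unassigned) F3. Et3SiCl and imidazole in CH2Cl2 at −20 °C silylate only the far less hindered C4 hydroxyl to give the 4-O-triethylsilyl ether of this diol F4. Dess–Martin periodinane with NaHCO3 re-oxidises the C8 carbinol to the 4-O-triethylsilyl ether of 20 F5. HF·pyridine in THF removes the silyl group and the route is rejoined at 20.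

Step 2 (Michael addition) may be slow or poorly selective because the 3,4-dimethoxyphenyl group makes 3 a weak acceptor. The fallback sets out from 3 and uses chiral Lewis-acid activation of the malonate instead of enamine activation. S-Ethyl propanethioate is converted (LiN(iPr)2, Me3SiCl, THF, −78 °C) into (Z)-1-(ethylsulfanyl)-1-(trimethylsilyloxy)prop-1-ene F1. This adds to 3 in a Mukaiyama–Michael reaction catalysed by the bis(oxazoline) complex [Cu(C17H30N2O2)](SbF6)2 (divalent copper, 10 mol %; ligand 2,2'-(propane-2,2-diyl)bis(4-tert-butyl-4,5-dihydrooxazole)) in CH2Cl2/(CF3)2CHOH at −78 °C. The product is dimethyl 2-[(1S,2R)-1-(3,4-dimethoxyphenyl)-3-(ethylsulfanyl)-2-methyl-3-oxopropyl]propanedioate F2. The ligand antipode and, if needed, the ketene-acetal geometry are chosen to give this syn isomer, which I have not confirmed from precedent. Fukuyama reduction (Et3SiH, Pd on carbon, zerovalent palladium, acetone, rt) converts the thioester into aldehyde 5, where the route is rejoined.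

**Further compounds**
F1 | step 2 | (Z)-1-(ethylsulfanyl)-1-(trimethylsilyloxy)prop-1-ene | C/C=C(\SCC)O[Si](C)(C)C
F2 | step 2 | dimethyl 2-[(1S,2R)-1-(3,4-dimethoxyphenyl)-3-(ethylsulfanyl)-2-methyl-3-oxopropyl]propanedioate | CCSC(=O)[C@H](C)[C@@H](c1ccc(OC)c(OC)c1)C(C(=O)OC)C(=O)OC
F3 | step 14 | 1-allyl-6-(3,4-dimethoxyphenyl)-3,5-dimethoxy-7-methylbicyclo[3.2.1]oct-2-ene-4,8-diol, ring stereocentres as in 20 (4-endo OH, C8 carbinol unassigned) | C=CC[C@]12C=C(OC)[C@@H](O)[C@](OC)(C1O)[C@H](c3ccc(OC)c(OC)c3)[C@H]2C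
F4 | step 14 | 4-O-triethylsilyl ether of F3 | C=CC[C@]12C=C(OC)[C@@H](O[Si](CC)(CC)CC)[C@](OC)(C1O)[C@H](c3ccc(OC)c(OC)c3)[C@H]2C
F5 | step 14 | 4-O-triethylsilyl ether of 20 | C=CC[C@]12C=C(OC)[C@@H](O[Si](CC)(CC)CC)[C@](OC)(C1=O)[C@H](c3ccc(OC)c(OC)c3)[C@H]2C
F6 | step 15 | (1S,4S,5S,6S,7R)-1-allyl-6-(3,4-dimethoxyphenyl)-3,5-dimethoxy-7-methyl-8-oxobicyclo[3.2.1]oct-2-en-4-yl chloroacetate | C=CC[C@]12C=C(OC)[C@H](OC(=O)CCl)[C@](OC)(C1=O)[C@H](c3ccc(OC)c(OC)c3)[C@H]2C
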